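Free catalyst and intermediates A, B, C and D sum to the catalyst you charged, so you inherit a small fixed crew, and what counts is how long one turn takes it.

all flasks: substrate 0.028 M; free catalyst 15 µM; time 20 min

| charge | reagent |
|---|---|
| Sunday's | 0.340 M |
| Friday's | 0.170 M |
| Monday's | 0.0840 M |

    substrate + catalyst intermediate A → catalyst intermediate B (k1 = 330 M⁻¹ s⁻¹)
    catalyst intermediate C → catalyst intermediate D (k2 = 1.9 s⁻¹)
    reagent + free catalyst ⇌ catalyst intermediate A (K3 = 120 M⁻¹, k3 = 22 M⁻¹ s⁻¹)
    reagent + by-product ⇌ idle adduct, settled at all times (K4 = 4.1 M⁻¹)
    catalyst intermediate B ⇌ by-product + catalyst intermediate C (K5 = 1.3 M, k5 = 88 s⁻¹)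
    catalyst intermediate D ⇌ free catalyst + product (K6 = 0.0040 M, k6 = 2.1 s⁻¹)

1. part of the substrate that has reacted at the end, Sunday's
2. part of the substrate that has reacted at the end, Friday's
3. part of the substrate that has reacted at the end, Monday's
4. what raising the concentration of reagent from its lowest to its highest value here does to the part of the substrate that has reacted (changes below 5 percentage points count as none) (it falls / no change / it rises)

- by-product is meant together with its idle adduct
- run time (Sunday's): 20 min

On the bench you find substrate and reagent, with that trace of catalyst going round. Call x the fraction of substrate reacted. Each turn makes one product, and the catalyst charge times the run, over the substrate charge, gives 0.643 s of catalyst time per substrate.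

With each intermediate in balance, the waits add up: 1.12 s at A, B, C and D, plus the wait of free catalyst for reagent, with substrate and reagent both held at their charge. A turn therefore starts at 1.26 s in Sunday's, 1.39 s in Friday's and 1.66 s in Monday's.

But free catalyst also meets product and drops back into D, and each return costs another stay there. So a turn lengthens in step with x, by the drag, the seconds gained between nothing reacted and the whole charge: substrate charge over K6, k3 and reagent multiplied, 1.87 s in Friday's, 0.936 s in Sunday's, 3.79 s in Monday's.

Summing the turns, the starting turn times x, plus half the drag times x squared, equals the catalyst time. I commit to 44.0% for Sunday's, 37.0% for Friday's and 29.0% for Monday's; from lowest to highest reagent, it rises. Expect substrate still standing at 20 min, with intermediate D as the resting state. Don't thin the reagent: Monday's drag is longer than Sunday's.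

The forecast gives 42.7% for Sunday's, lower than my figure, 36% for Friday's and 28% for Monday's, and says it rises, since “more reagent recaptures free catalyst faster against this inhibition”.

The flasks give 42.6% for Sunday's, 35.8% for Friday's and 27.8% for Monday's: it rises, by 15 percentage points. Monday's stands there at the end of the run through two things acting together, each a part of it: the short run, against >99.9% at ten times the length, and the return of free catalyst and product into D, whose removal gives 36.7%; zero drag reckons 38.7%. To part Monday's answer from the forecast by a change that counts, 5 points, free catalyst has to go to 11.6 µM or 18.7 µM. For Friday's flask read at 30 min, its drag reckons 51.5%, and that flask stands at 49.0%.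

All constants stand for no real mixture; the rest is arithmetic.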